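**Late times.** At late times the substrate has left by two exits, and I want the share each takes.

- spring: substrate 0.058 M; reagent 0.0520 M; free catalyst 0.29 mM; second catalyst 0.58 mM; time 2.5 d
- noon: substrate 0.058 M; reagent 0.0680 M; free catalyst 0.29 mM; second catalyst 0.58 mM; time 2.5 d

    substrate + free catalyst ⇌ free catalyst + open intermediate (K1 = 0.75, k1 = 376 M⁻¹ h⁻¹)
    second catalyst + open intermediate ⇌ catalyst intermediate (K2 = 7.0 M⁻¹, k2 = 3240 M⁻¹ h⁻¹)
    reagent + catalyst intermediate → second catalyst + target (k3 = 246 M⁻¹ h⁻¹)
    open intermediate → side product (k4 = 0.0763 h⁻¹)
    free catalyst + free catalyst ⇌ resting dimer (K5 = 3590 M⁻¹, k5 = 15600 M⁻¹ h⁻¹)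
    substrate + reagent → uncatalysed product (k6 = 1.66 M⁻¹ h⁻¹)

1. which of these there is most of at the end, counted by the substrate in it, spring (uncatalysed product / substrate / side product / target)
2. which of these there is most of at the end, counted by the substrate in it, noon (uncatalysed product / substrate / side product / target)
3. final amount of the leader among these, as a percentage of the substrate charged, in spring
4. final amount of the leader among these, as a percentage of the substrate charged, in noon

**Frozen levels.** Free catalyst at its charge pairs up at a pace of 4.52 h⁻¹, far faster than substrate would open at 0.109 h⁻¹ with all of it free, so I freeze free catalyst at its dimer equilibrium, 0.143 mM. Substrate then opens at 0.0538 h⁻¹ and closes again at 0.0717 h⁻¹. Spring's reagent takes catalyst intermediate at 12.8 h⁻¹, far slower than catalyst intermediate comes apart at 463 h⁻¹, so I hold it at equilibrium with second catalyst and open intermediate.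

**Exit share.** With c(reagent) frozen, the background is pseudo-first-order in substrate: 0.0863 h⁻¹ in spring, 0.113 h⁻¹ at noon. Open intermediate leaves forward at 0.128 h⁻¹ in spring and 0.144 h⁻¹ at noon, so the real drain through it is the opening pace times forward pace over forward plus closing pace: 0.0345 h⁻¹ in spring, 0.0359 h⁻¹ at noon. Background over background plus drain gives 71.4% in spring and 75.9% at noon: the exit share, the part of the substrate leaving as uncatalysed product at a given c(reagent).

**The bracket.** Those charge values are my tops. At them spring's substrate halves in 5.74 h, far shorter than the 60 h run. For low marks I freeze c(reagent) at what the top share leaves, 10.6 mM in spring and 24.0 mM at noon, which gives 37.3% and 56.0%. At the mean of charge and low level, 31.3 mM and 46.0 mM, I commit to 61.7% in spring and 69.3% at noon, with uncatalysed product leading both.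

**Forecast, result.** The forecast says uncatalysed product in both flasks, at 59% in spring and 66% at noon, since “the extra reagent at noon pushes its share a little higher”, and both figures lie below my tops and above my lows. The flasks give uncatalysed product at 58.5% in spring and uncatalysed product at 67.5% at noon.

**Falling reagent.** Spring ends 13 percentage points under its exit share at charge, 71.4%, and falling reagent is a part of that gap: held at its charge, spring ends at 71.3% against 58.5%. The gap between noon and spring comes from their difference in c(reagent): with spring's reagent, noon reads 58.5% against 67.5%. The neighbour of noon charged with 0.017 M reagent has an exit share at charge of 48.1%. Its reagent ends at 8.77% of its charge, and it reads 23.4% uncatalysed product against 54.3% side product.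

The constants used here are those of an exercise; the run is a simulation.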